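The target is divided at the C8–C9 bridge into a cis-decalin tetrazolyl sulfone (rings C and D) and an oxepane-fused cyclohexane aldehyde (rings A and B), joined by Julia–Kocienski olefination and diimide reduction. The strategy rests on one bond of ring D, C6–C21, which links the ring-fusion methine to the gem-dimethyl carbon. Iron-hydride hydrogen-atom transfer to the isopropenyl end of a 4-substituted 2-(silyloxymethyl)cyclohex-2-enone makes a tertiary radical that adds 6-exo to the enone β-carbon: ring D, the hindered tertiary–quaternary bond and the C6 and C7 stereocentres arise in one operation. The precursor carries C5 and C24 from a single Sharpless epoxide.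

Key step: step 11

Remark on labels: backbone atoms are labelled in the order of the target SMILES, branch methyls and hydroxyl oxygens not counted (C1 vinylic methyl; C2–C7 ring C; C8–C9 bridge; C10, C11, C17–C20 ring B; C11–C15, O16, C17 ring A; C5, C6, C21–C24 ring D); compound names use IUPAC locants.
Assumption: the enantiomer of the Shi ketone (L-fructose configuration, prepared from L-sorbose) is available as a catalyst; this enantiomer is required because C14, C17 and C11 derive from (S)-configured epoxide carbons.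

**Right half (rings C and D)**

Step 1
Reactants: 1 but-2-yn-1-ol
Product: 2 (2Z)-3-iodobut-2-en-1-ol
Conditions: NaAlH2(OCH2CH2OMe)2, Et2O, 0 °C to rt; then I2, THF, −78 °C
Reagents that add atoms: iodine, [I][I]
Why: Hydroxyl-directed trans-hydroalumination of the propargylic alcohol places aluminium on C3 cis to the carbinol carbon, and iodinolysis of the alkenylalanate with retention should give only the Z-iodoalkene.

Step 2
Reactants: 2 (2Z)-3-iodobut-2-en-1-ol; 3 4-bromo-2-methylbut-1-ene
Product: 5 (2Z)-3,6-dimethylhepta-2,6-dien-1-ol, via (3-methylbut-3-en-1-yl)zinc bromide 4 (not isolated)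
Conditions: 3, Zn dust, LiCl, THF, 40 °C; then 2, PdCl2(dppf) (3 mol%), THF, rt to 50 °C
Reagents that add atoms: none
Why: Negishi sp2–sp3 cross-coupling of an alkenyl iodide with a primary alkylzinc halide proceeds with retention of alkene geometry, the chelating ferrocenyl diphosphine suppressing β-hydride elimination, and the free hydroxyl is tolerated by the organozinc used in excess.

Step 3
Reactants: 5 (2Z)-3,6-dimethylhepta-2,6-dien-1-ol
Product: 6 [(2R,3S)-3-methyl-3-(3-methylbut-3-en-1-yl)oxiran-2-yl]methanol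
Conditions: Ti(OiPr)4 (10 mol%), D-(−)-diethyl tartrate (12 mol%), t-BuOOH, 4 Å molecular sieves, CH2Cl2, −20 °C
Reagents that add atoms: tert-butyl hydroperoxide, CC(C)(C)OO
Why: Sharpless asymmetric epoxidation is confined to the allylic alkene, and with the D-tartrate the Z-alcohol should give the (2R,3S)-epoxide (the sense known for nerol), which fixes C24 and, latently, C5.

Step 4
Reactants: 6 [(2R,3S)-3-methyl-3-(3-methylbut-3-en-1-yl)oxiran-2-yl]methanol; 7 but-3-en-1-ylmagnesium bromide
Product: 8 (2S,3S)-2-(but-3-en-1-yl)-3,6-dimethylhept-6-ene-1,3-diol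
Conditions: 7 (3.5 equiv), CuI (20 mol%), THF, −40 to 0 °C
Reagents that add atoms: none
Why: Copper-catalysed Grignard opening of a 3,3-disubstituted 2,3-epoxy alcohol takes place at C2, because the quaternary C3 is shielded, with inversion, so that C5 is set relative to C24 by the epoxide geometry.

Step 5
Reactants: 8 (2S,3S)-2-(but-3-en-1-yl)-3,6-dimethylhept-6-ene-1,3-diol
Product: 9 (2S,3S)-2-(but-3-en-1-yl)-3,6-dimethyl-1,3-bis[(triethylsilyl)oxy]hept-6-ene
Conditions: Et3SiOTf (2.6 equiv), 2,6-lutidine, CH2Cl2, −78 to 0 °C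
Reagents that add atoms: triethylsilyl trifluoromethanesulfonate, CC[Si](CC)(CC)OS(=O)(=O)C(F)(F)F
Why: Silyl triflate with a hindered pyridine base silylates the primary and the tertiary hydroxyl; the tertiary ether prevents retro-aldol cleavage of the C5–C24 bond in the basic steps that follow.

Step 6
Reactants: 9 (2S,3S)-2-(but-3-en-1-yl)-3,6-dimethyl-1,3-bis[(triethylsilyl)oxy]hept-6-ene
Product: 10 (2R)-2-[(2S)-5-methyl-2-[(triethylsilyl)oxy]hex-5-en-2-yl]hex-5-enal
Conditions: (COCl)2, DMSO, CH2Cl2, −78 to −30 °C; then Et3N, −78 °C to rt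
Reagents that add atoms: none
Why: Under Swern conditions a primary triethylsilyl ether is cleaved and oxidised in the same flask while the tertiary silyl ether stays, which gives the aldehyde without a separate deprotection and, at low temperature, without epimerisation at C5.

Step 7
Reactants: 10 (2R)-2-[(2S)-5-methyl-2-[(triethylsilyl)oxy]hex-5-en-2-yl]hex-5-enal
Product: 11 (2R)-2-[(2S)-5-methyl-2-[(triethylsilyl)oxy]hex-5-en-2-yl]-5-oxohexanal
Conditions: PdCl2 (10 mol%), CuCl (1 equiv), O2 (1 atm), DMF/H2O 7:1, rt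
Reagents that add atoms: water, O
Why: Tsuji–Wacker oxidation converts the monosubstituted alkene into the methyl ketone with Markovnikov selectivity, whereas the 1,1-disubstituted alkene is not a substrate under these conditions.

Step 8
Reactants: 11 (2R)-2-[(2S)-5-methyl-2-[(triethylsilyl)oxy]hex-5-en-2-yl]-5-oxohexanal
Product: 12 (4S)-4-[(2S)-5-methyl-2-[(triethylsilyl)oxy]hex-5-en-2-yl]cyclohex-2-en-1-one
Conditions: 0.1 M aq. KOH, n-Bu4NOH (cat.), THF/Et2O, rt to 40 °C
Reagents that add atoms: none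
Why: Intramolecular aldol condensation, in which only the methyl ketone enolate can close a six-membered ring onto the aldehyde; dehydration gives the 4-substituted cyclohex-2-enone, and the C5 methine, shielded by the neighbouring quaternary carbon, should keep its configuration in dilute base.

Step 9
Reactants: 12 (4S)-4-[(2S)-5-methyl-2-[(triethylsilyl)oxy]hex-5-en-2-yl]cyclohex-2-en-1-one; 13 formaldehyde
Product: 14 (4S)-2-(hydroxymethyl)-4-[(2S)-5-methyl-2-[(triethylsilyl)oxy]hex-5-en-2-yl]cyclohex-2-en-1-one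
Conditions: 37% aq. CH2O, imidazole (1 equiv), THF/1 M aq. NaHCO3, rt
Reagents that add atoms: none
Why: Morita–Baylis–Hillman reaction of a cyclic enone with formaldehyde under imidazole catalysis installs the α-hydroxymethyl group, and the weakly basic medium leaves the silyl ether and C5 untouched.

Step 10
Reactants: 14 (4S)-2-(hydroxymethyl)-4-[(2S)-5-methyl-2-[(triethylsilyl)oxy]hex-5-en-2-yl]cyclohex-2-en-1-one
Product: 15 (4S)-4-[(2S)-5-methyl-2-[(triethylsilyl)oxy]hex-5-en-2-yl]-2-{[(triethylsilyl)oxy]methyl}cyclohex-2-en-1-one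
Conditions: Et3SiCl, imidazole, CH2Cl2, 0 °C
Reagents that add atoms: chlorotriethylsilane, CC[Si](Cl)(CC)CC
Why: Standard silylation of the primary allylic alcohol; a triethylsilyl group is chosen because the primary ether can later be removed in the presence of the tertiary one.

Step 11
Reactants: 15 (4S)-4-[(2S)-5-methyl-2-[(triethylsilyl)oxy]hex-5-en-2-yl]-2-{[(triethylsilyl)oxy]methyl}cyclohex-2-en-1-one
Product: 16 (1R,4aS,5S,8aS)-5,8,8-trimethyl-5-[(triethylsilyl)oxy]-1-{[(triethylsilyl)oxy]methyl}octahydronaphthalen-2(1H)-one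
Conditions: Fe(acac)3 (30 mol%), PhSiH3 (2.5 equiv), EtOH/(CH2OH)2/THF (degassed), 60 °C
Reagents that add atoms: none
Why: The iron hydride formed from Fe(acac)3 and PhSiH3 transfers a hydrogen atom to the terminal CH2 of the 1,1-disubstituted alkene, the nucleophilic tertiary C21 radical adds to the electrophilic enone carbon C6, and the α-keto radical is reduced by divalent iron to the enolate and protonated by ethanol (metal-hydride hydrogen-atom-transfer Giese cyclisation, the known reductive olefin–enone coupling in its intramolecular form). Ring D closes in the 6-exo-trig mode. C6 is controlled by the C5 stereocentre, because the three-atom tether reaches C6 only along the axial trajectory on the face syn to the C5–C24 bond, so the ring fusion must be cis. C7 is set by kinetic axial protonation of the enolate anti to the pseudoaxial C6–C21 bond, which places H7 cis to H6 and the silyloxymethyl arm cis to C21. The step needs chemoselective hydrogen-atom transfer to the electron-rich isopropenyl group and not to the electron-poor trisubstituted enone alkene, which the polarity difference secures. A neutral work-up is used so that C7 does not equilibrate, and C5 and C24 are carried through unchanged.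

Step 12
Reactants: 16 (1R,4aS,5S,8aS)-5,8,8-trimethyl-5-[(triethylsilyl)oxy]-1-{[(triethylsilyl)oxy]methyl}octahydronaphthalen-2(1H)-one
Product: 17 (1R,4aS,5S,8aS)-5,8,8-trimethyl-5-[(triethylsilyl)oxy]-1-{[(triethylsilyl)oxy]methyl}-1,4,4a,5,6,7,8,8a-octahydronaphthalen-2-yl trifluoromethanesulfonate
Conditions: KN(SiMe3)2 (1.3 equiv), THF, −78 °C (ketone added to base); then PhNTf2, −78 to −20 °C
Reagents that add atoms: N-phenylbis(trifluoromethanesulfonimide), O=S(=O)(N(c1ccccc1)S(=O)(=O)C(F)(F)F)C(F)(F)F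
Why: Kinetic deprotonation removes a proton from the C3 methylene and not from the hindered C7 methine, so that the enol triflate has the C2=C3 double bond and C7 is neither epimerised nor exposed to β-elimination of the silyloxy group.

Step 13
Reactants: 17 (1R,4aS,5S,8aS)-5,8,8-trimethyl-5-[(triethylsilyl)oxy]-1-{[(triethylsilyl)oxy]methyl}-1,4,4a,5,6,7,8,8a-octahydronaphthalen-2-yl trifluoromethanesulfonate
Product: 19 [(1S,4aS,5S,8aR)-2,5,8,8-tetramethyl-5-[(triethylsilyl)oxy]-1,4,4a,5,6,7,8,8a-octahydronaphthalen-1-yl]methanol, via methyl-coupled bis(triethylsilyl) ether 18 (not isolated)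
Conditions: MeMgBr, Fe(acac)3 (5 mol%), THF/NMP, −30 to 0 °C; aqueous work-up; then PPTS (20 mol%), MeOH/CH2Cl2, 0 °C
Reagents that add atoms: methylmagnesium bromide, C[Mg]Br
Why: Iron-catalysed Kumada-type coupling of the alkenyl triflate with the methyl Grignard reagent installs the vinylic methyl C1, and mild acid methanolysis then cleaves the primary triethylsilyl ether much faster than the hindered tertiary one.

Step 14
Reactants: 19 [(1S,4aS,5S,8aR)-2,5,8,8-tetramethyl-5-[(triethylsilyl)oxy]-1,4,4a,5,6,7,8,8a-octahydronaphthalen-1-yl]methanol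
Product: 20 1-phenyl-5-({[(1S,4aS,5S,8aS)-2,5,8,8-tetramethyl-5-[(triethylsilyl)oxy]-1,4,4a,5,6,7,8,8a-octahydronaphthalen-1-yl]methyl}sulfanyl)-1H-tetrazole
Conditions: 1-phenyl-1H-tetrazole-5-thiol, PPh3, DIAD, THF, 0 °C to rt
Reagents that add atoms: 1-phenyl-1H-tetrazole-5-thiol, Sc1nnnn1-c1ccccc1
Why: Mitsunobu thioetherification acts on the primary alcohol only; the tertiary silyl ether and the alkene are inert.

Step 15
Reactants: 20 1-phenyl-5-({[(1S,4aS,5S,8aS)-2,5,8,8-tetramethyl-5-[(triethylsilyl)oxy]-1,4,4a,5,6,7,8,8a-octahydronaphthalen-1-yl]methyl}sulfanyl)-1H-tetrazole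
Product: 21 1-phenyl-5-({[(1S,4aS,5S,8aS)-2,5,8,8-tetramethyl-5-[(triethylsilyl)oxy]-1,4,4a,5,6,7,8,8a-octahydronaphthalen-1-yl]methyl}sulfonyl)-1H-tetrazole
Conditions: (NH4)6Mo7O24·4H2O (10 mol%), 30% aq. H2O2, EtOH, 0 °C to rt
Reagents that add atoms: hydrogen peroxide, OO
Why: Molybdate-catalysed peroxide oxidation takes the sulfide to the sulfone and is known to spare trisubstituted alkenes.

**Left half (rings A and B)**

Step 16
Reactants: 22 methyl acetoacetate; 23 geranyl bromide
Product: 24 methyl (6E)-7,11-dimethyl-3-oxododeca-6,10-dienoate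
Conditions: NaH, THF, 0 °C; n-BuLi, 0 °C; then 23, 0 °C to rt
Reagents that add atoms: none
Why: Alkylation of the acetoacetate dianion occurs at the more basic γ-carbon (Weiler alkylation) by direct displacement of the allylic bromide, so the E geometry is retained.

Step 17
Reactants: 24 methyl (6E)-7,11-dimethyl-3-oxododeca-6,10-dienoate
Product: 25 methyl (2Z,6E)-3-[(diethoxyphosphoryl)oxy]-7,11-dimethyldodeca-2,6,10-trienoate
Conditions: NaH, Et2O, 0 °C; then ClP(O)(OEt)2
Reagents that add atoms: diethyl chlorophosphate, CCOP(=O)(Cl)OCC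
Why: O-Phosphorylation of the chelated sodium enolate of the β-keto ester gives the Z-enol phosphate.

Step 18
Reactants: 25 methyl (2Z,6E)-3-[(diethoxyphosphoryl)oxy]-7,11-dimethyldodeca-2,6,10-trienoate
Product: 26 methyl (2Z,6E)-7,11-dimethyl-3-[(trimethylsilyl)methyl]dodeca-2,6,10-trienoate
Conditions: Me3SiCH2MgCl, Ni(acac)2 (5 mol%), THF, 0 °C to rt
Reagents that add atoms: (trimethylsilyl)methylmagnesium chloride, C[Si](C)(C)C[Mg]Cl
Why: Nickel-catalysed Kumada-type coupling of the enol phosphate with retention gives the Z-allylsilane in which the ester is trans to the chain, as ring closure to an equatorial C9 requires.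

Step 19
Reactants: 26 methyl (2Z,6E)-7,11-dimethyl-3-[(trimethylsilyl)methyl]dodeca-2,6,10-trienoate
Product: 27 methyl (2Z,6S,7S,10S)-6,7:10,11-diepoxy-7,11-dimethyl-3-[(trimethylsilyl)methyl]dodec-2-enoate
Conditions: ent-Shi ketone (60 mol%), KHSO5 (as 2KHSO5·KHSO4·K2SO4), K2CO3, n-Bu4NHSO4, aq. Na2B4O7/Na2EDTA buffer, MeCN/CH2(OMe)2, 0 °C
Reagents that add atoms: potassium peroxymonosulfate, [K+].OOS(=O)(=O)[O-]
Why: Shi asymmetric epoxidation by the chiral dioxirane oxidises the two electron-rich trisubstituted alkenes with catalyst control, giving the (S)-configured epoxide carbons that become C14, C17 and C11, and leaves the ester-conjugated allylsilane alkene.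

Step 20
Reactants: 27 methyl (2Z,6S,7S,10S)-6,7:10,11-diepoxy-7,11-dimethyl-3-[(trimethylsilyl)methyl]dodec-2-enoate
Product: 29 methyl (3S,5aS,6R,9aS)-3-hydroxy-2,2,5a-trimethyl-7-methylidenedecahydro-1-benzoxepine-6-carboxylate, via its 3-O-trimethylsilyl ether 28 (not isolated)
Conditions: Me3SiOTf (1.2 equiv), 2,6-di-tert-butyl-4-methylpyridine, CH2Cl2, −78 °C; then aq. citric acid/MeOH, 0 °C
Reagents that add atoms: none
Why: The silyl triflate activates the terminal epoxide, the neighbouring epoxide oxygen opens it at the tertiary carbon C15 (7-endo) to an epoxonium ion, and the allylsilane attacks the tertiary C11 anti through a chair to close ring B and lose silicon as the exocyclic alkene (tandem oxacyclisation–carbacyclisation, an epoxide-initiated cation–olefin cascade terminated by an allylsilane); C14 and C17 retain the epoxide configuration, C11 is inverted, and the equatorial C10 ester follows from the Z-allylsilane geometry.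

Step 21
Reactants: 29 methyl (3S,5aS,6R,9aS)-3-hydroxy-2,2,5a-trimethyl-7-methylidenedecahydro-1-benzoxepine-6-carboxylate
Product: 30 methyl (3S,5aS,6S,7S,9aS)-3-hydroxy-2,2,5a-trimethyloctahydro-2H-spiro[1-benzoxepine-7,2'-oxirane]-6-carboxylate (epoxide oxygen equatorial, anti to the C11 methyl)
Conditions: mCPBA, NaHCO3, CH2Cl2, 0 °C
Reagents that add atoms: 3-chloroperbenzoic acid, OOC(=O)c1cccc(Cl)c1
Why: Prilezhaev epoxidation of the exocyclic alkene should occur from the equatorial face, because the axial face is blocked by the syn-axial C11 methyl, as is usual for 8(17)-ene systems of the labdane and drimane type.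

Step 22
Reactants: 30 methyl (3S,5aS,6S,7S,9aS)-3-hydroxy-2,2,5a-trimethyloctahydro-2H-spiro[1-benzoxepine-7,2'-oxirane]-6-carboxylate
Product: 31 (3S,5aS,6R,7S,9aS)-6-(hydroxymethyl)-2,2,5a,7-tetramethyldecahydro-1-benzoxepine-3,7-diol
Conditions: LiAlH4, THF, 0 °C to reflux
Reagents that add atoms: none
Why: Hydride reduces the ester to the C9 carbinol and opens the spiro-epoxide at its CH2 terminus, which leaves the C20 oxygen equatorial and the new methyl axial.

Step 23
Reactants: 31 (3S,5aS,6R,7S,9aS)-6-(hydroxymethyl)-2,2,5a,7-tetramethyldecahydro-1-benzoxepine-3,7-diol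
Product: 32 (3S,5aS,6R,7S,9aS)-2,2,5a,7-tetramethyl-3,7-bis[(triethylsilyl)oxy]-6-{[(triethylsilyl)oxy]methyl}decahydro-1-benzoxepine
Conditions: Et3SiOTf (4 equiv), 2,6-lutidine, CH2Cl2, −78 to 0 °C
Reagents that add atoms: triethylsilyl trifluoromethanesulfonate, CC[Si](CC)(CC)OS(=O)(=O)C(F)(F)F
Why: Exhaustive silylation with the silyl triflate covers the primary, secondary and tertiary hydroxyls; the C20 ether blocks retro-aldol ring opening once C9 is an aldehyde.

Step 24
Reactants: 32 (3S,5aS,6R,7S,9aS)-2,2,5a,7-tetramethyl-3,7-bis[(triethylsilyl)oxy]-6-{[(triethylsilyl)oxy]methyl}decahydro-1-benzoxepine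
Product: 33 (3S,5aS,6S,7S,9aS)-2,2,5a,7-tetramethyl-3,7-bis[(triethylsilyl)oxy]decahydro-1-benzoxepine-6-carbaldehyde
Conditions: (COCl)2, DMSO, CH2Cl2, −78 to −30 °C; then Et3N, −78 °C to rt
Reagents that add atoms: none
Why: Swern conditions cleave and oxidise only the primary triethylsilyl ether, and the aldehyde stays equatorial at C10, its more stable orientation.

**Fragment union and end game**

Step 25
Reactants: 21 1-phenyl-5-({[(1S,4aS,5S,8aS)-2,5,8,8-tetramethyl-5-[(triethylsilyl)oxy]-1,4,4a,5,6,7,8,8a-octahydronaphthalen-1-yl]methyl}sulfonyl)-1H-tetrazole; 33 (3S,5aS,6S,7S,9aS)-2,2,5a,7-tetramethyl-3,7-bis[(triethylsilyl)oxy]decahydro-1-benzoxepine-6-carbaldehyde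
Product: 34 (E)-C8=C9 alkene joining C7 of the decalin of 21 to C10 of the benzoxepane of 33, tris(triethylsilyl) ether, all stereocentres as in 21 and 33
Conditions: 21, KN(SiMe3)2 (1.1 equiv), DME, −60 °C; then 33, −60 °C to rt
Reagents that add atoms: none
Why: Julia–Kocienski olefination, in which the sulfonyl carbanion adds to the aldehyde and Smiles rearrangement with loss of SO2 and the tetrazolate gives the alkene; alkene geometry is irrelevant because the double bond is reduced next, and carbonyl addition replaces an unfavourable substitution at a primary carbon flanked by two fully substituted centres.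

Step 26
Reactants: 34 (E)-C8=C9 alkene, tris(triethylsilyl) ether
Product: 35 C8–C9 saturated tris(triethylsilyl) ether of the target (O-silyl at C14, C20 and C24)
Conditions: 2-nitrobenzenesulfonohydrazide (excess, in portions), Et3N, CH2Cl2, rt
Reagents that add atoms: none
Why: Diimide reduction transfers hydrogen concertedly to the 1,2-disubstituted alkene and is far slower with the trisubstituted C2=C3 alkene, so the ring C double bond should remain without migration.

Step 27
Reactants: 35 C8–C9 saturated tris(triethylsilyl) ether of the target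
Product: 36 target
Conditions: Bu4NF, THF, rt to 50 °C
Reagents that add atoms: none
Why: Fluoride-mediated desilylation removes the secondary and both tertiary triethylsilyl ethers under non-acidic conditions that cannot ionise the tertiary carbinols or isomerise the alkene.

**Compound list**

1 | but-2-yn-1-ol | CC#CCO | starting material
2 | (2Z)-3-iodobut-2-en-1-ol | C/C(I)=C/CO | intermediate
3 | 4-bromo-2-methylbut-1-ene | CC(=C)CCBr | starting material
4 | (3-methylbut-3-en-1-yl)zinc bromide | CC(=C)CC[Zn]Br | intermediate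
5 | (2Z)-3,6-dimethylhepta-2,6-dien-1-ol | C/C(CCC(C)=C)=C/CO | intermediate
6 | [(2R,3S)-3-methyl-3-(3-methylbut-3-en-1-yl)oxiran-2-yl]methanol | OC[C@H]1O[C@@]1(C)CCC(C)=C | intermediate
7 | but-3-en-1-ylmagnesium bromide | C=CCC[Mg]Br | starting material
8 | (2S,3S)-2-(but-3-en-1-yl)-3,6-dimethylhept-6-ene-1,3-diol | C=CCC[C@H]([C@@](C)(O)CCC(C)=C)CO | intermediate
9 | (2S,3S)-2-(but-3-en-1-yl)-3,6-dimethyl-1,3-bis[(triethylsilyl)oxy]hept-6-ene | C=CCC[C@H]([C@@](C)(O[Si](CC)(CC)CC)CCC(C)=C)CO[Si](CC)(CC)CC | intermediate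
10 | (2R)-2-[(2S)-5-methyl-2-[(triethylsilyl)oxy]hex-5-en-2-yl]hex-5-enal | C=CCC[C@H]([C@@](C)(O[Si](CC)(CC)CC)CCC(C)=C)C=O | intermediate
11 | (2R)-2-[(2S)-5-methyl-2-[(triethylsilyl)oxy]hex-5-en-2-yl]-5-oxohexanal | CC(=O)CC[C@H]([C@@](C)(O[Si](CC)(CC)CC)CCC(C)=C)C=O | intermediate
12 | (4S)-4-[(2S)-5-methyl-2-[(triethylsilyl)oxy]hex-5-en-2-yl]cyclohex-2-en-1-one | O=C1CC[C@H]([C@@](C)(O[Si](CC)(CC)CC)CCC(C)=C)C=C1 | intermediate
13 | formaldehyde | C=O | starting material
14 | (4S)-2-(hydroxymethyl)-4-[(2S)-5-methyl-2-[(triethylsilyl)oxy]hex-5-en-2-yl]cyclohex-2-en-1-one | O=C1CC[C@H]([C@@](C)(O[Si](CC)(CC)CC)CCC(C)=C)C=C1CO | intermediate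
15 | (4S)-4-[(2S)-5-methyl-2-[(triethylsilyl)oxy]hex-5-en-2-yl]-2-{[(triethylsilyl)oxy]methyl}cyclohex-2-en-1-one | O=C1CC[C@H]([C@@](C)(O[Si](CC)(CC)CC)CCC(C)=C)C=C1CO[Si](CC)(CC)CC | intermediate
16 | (1R,4aS,5S,8aS)-5,8,8-trimethyl-5-[(triethylsilyl)oxy]-1-{[(triethylsilyl)oxy]methyl}octahydronaphthalen-2(1H)-one | O=C1CC[C@H]2[C@@H]([C@@H]1CO[Si](CC)(CC)CC)C(C)(C)CC[C@]2(C)O[Si](CC)(CC)CC | intermediate
17 | (1R,4aS,5S,8aS)-5,8,8-trimethyl-5-[(triethylsilyl)oxy]-1-{[(triethylsilyl)oxy]methyl}-1,4,4a,5,6,7,8,8a-octahydronaphthalen-2-yl trifluoromethanesulfonate | O=S(=O)(OC1=CC[C@H]2[C@@H]([C@@H]1CO[Si](CC)(CC)CC)C(C)(C)CC[C@]2(C)O[Si](CC)(CC)CC)C(F)(F)F | intermediate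
18 | triethyl{[(1S,4aS,5S,8aR)-2,5,8,8-tetramethyl-5-[(triethylsilyl)oxy]-1,4,4a,5,6,7,8,8a-octahydronaphthalen-1-yl]methoxy}silane | CC1=CC[C@H]2[C@@H]([C@@H]1CO[Si](CC)(CC)CC)C(C)(C)CC[C@]2(C)O[Si](CC)(CC)CC | intermediate
19 | [(1S,4aS,5S,8aR)-2,5,8,8-tetramethyl-5-[(triethylsilyl)oxy]-1,4,4a,5,6,7,8,8a-octahydronaphthalen-1-yl]methanol | CC1=CC[C@H]2[C@@H]([C@@H]1CO)C(C)(C)CC[C@]2(C)O[Si](CC)(CC)CC | intermediate
20 | 1-phenyl-5-({[(1S,4aS,5S,8aS)-2,5,8,8-tetramethyl-5-[(triethylsilyl)oxy]-1,4,4a,5,6,7,8,8a-octahydronaphthalen-1-yl]methyl}sulfanyl)-1H-tetrazole | CC1=CC[C@H]2[C@@H]([C@@H]1CSc1nnnn1-c1ccccc1)C(C)(C)CC[C@]2(C)O[Si](CC)(CC)CC | intermediate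
21 | 1-phenyl-5-({[(1S,4aS,5S,8aS)-2,5,8,8-tetramethyl-5-[(triethylsilyl)oxy]-1,4,4a,5,6,7,8,8a-octahydronaphthalen-1-yl]methyl}sulfonyl)-1H-tetrazole | CC1=CC[C@H]2[C@@H]([C@@H]1CS(=O)(=O)c1nnnn1-c1ccccc1)C(C)(C)CC[C@]2(C)O[Si](CC)(CC)CC | intermediate
22 | methyl acetoacetate | COC(=O)CC(C)=O | starting material
23 | geranyl bromide | CC(C)=CCC/C(C)=C/CBr | starting material
24 | methyl (6E)-7,11-dimethyl-3-oxododeca-6,10-dienoate | COC(=O)CC(=O)CC/C=C(\C)CCC=C(C)C | intermediate
25 | methyl (2Z,6E)-3-[(diethoxyphosphoryl)oxy]-7,11-dimethyldodeca-2,6,10-trienoate | COC(=O)/C=C(\OP(=O)(OCC)OCC)CC/C=C(\C)CCC=C(C)C | intermediate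
26 | methyl (2Z,6E)-7,11-dimethyl-3-[(trimethylsilyl)methyl]dodeca-2,6,10-trienoate | COC(=O)/C=C(\C[Si](C)(C)C)CC/C=C(\C)CCC=C(C)C | intermediate
27 | methyl (2Z,6S,7S,10S)-6,7:10,11-diepoxy-7,11-dimethyl-3-[(trimethylsilyl)methyl]dodec-2-enoate | COC(=O)/C=C(\C[Si](C)(C)C)CC[C@@H]1O[C@@]1(C)CC[C@@H]1OC1(C)C | intermediate
28 | methyl (3S,5aS,6R,9aS)-2,2,5a-trimethyl-7-methylidene-3-[(trimethylsilyl)oxy]decahydro-1-benzoxepine-6-carboxylate | COC(=O)[C@H]1[C@]2(C)CC[C@H](O[Si](C)(C)C)C(C)(C)O[C@H]2CCC1=C | intermediate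
29 | methyl (3S,5aS,6R,9aS)-3-hydroxy-2,2,5a-trimethyl-7-methylidenedecahydro-1-benzoxepine-6-carboxylate | COC(=O)[C@H]1[C@]2(C)CC[C@H](O)C(C)(C)O[C@H]2CCC1=C | intermediate
30 | methyl (3S,5aS,6S,7S,9aS)-3-hydroxy-2,2,5a-trimethyloctahydro-2H-spiro[1-benzoxepine-7,2'-oxirane]-6-carboxylate | COC(=O)[C@H]1[C@]2(C)CC[C@H](O)C(C)(C)O[C@H]2CC[C@@]13CO3 | intermediate
31 | (3S,5aS,6R,7S,9aS)-6-(hydroxymethyl)-2,2,5a,7-tetramethyldecahydro-1-benzoxepine-3,7-diol | OC[C@H]1[C@]2(C)CC[C@H](O)C(C)(C)O[C@H]2CC[C@]1(C)O | intermediate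
32 | (3S,5aS,6R,7S,9aS)-2,2,5a,7-tetramethyl-3,7-bis[(triethylsilyl)oxy]-6-{[(triethylsilyl)oxy]methyl}decahydro-1-benzoxepine | CC[Si](CC)(CC)OC[C@H]1[C@]2(C)CC[C@H](O[Si](CC)(CC)CC)C(C)(C)O[C@H]2CC[C@]1(C)O[Si](CC)(CC)CC | intermediate
33 | (3S,5aS,6S,7S,9aS)-2,2,5a,7-tetramethyl-3,7-bis[(triethylsilyl)oxy]decahydro-1-benzoxepine-6-carbaldehyde | O=C[C@H]1[C@]2(C)CC[C@H](O[Si](CC)(CC)CC)C(C)(C)O[C@H]2CC[C@]1(C)O[Si](CC)(CC)CC | intermediate
34 | (E)-C8=C9 alkene, tris(triethylsilyl) ether of the 8,9-didehydro derivative of the target | CC1=CC[C@H]2[C@@H]([C@@H]1/C=C/[C@H]1[C@]3(C)CC[C@H](O[Si](CC)(CC)CC)C(C)(C)O[C@H]3CC[C@]1(C)O[Si](CC)(CC)CC)C(C)(C)CC[C@]2(C)O[Si](CC)(CC)CC | intermediate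
35 | tris(triethylsilyl) ether of the target (O-silyl at C14, C20, C24) | CC1=CC[C@H]2[C@@H]([C@@H]1CC[C@H]1[C@]3(C)CC[C@H](O[Si](CC)(CC)CC)C(C)(C)O[C@H]3CC[C@]1(C)O[Si](CC)(CC)CC)C(C)(C)CC[C@]2(C)O[Si](CC)(CC)CC | intermediate
36 | target | CC1=CC[C@H]2[C@@H]([C@@H]1CC[C@H]1[C@]3(C)CC[C@H](O)C(C)(C)O[C@H]3CC[C@]1(C)O)C(C)(C)CC[C@]2(C)O | target

**Step count**

Total: 27 steps (15 for the right half, 9 for the left half, 3 after the union). Longest linear sequence: 18 steps (steps 1–15 and 25–27).

**Steps most likely to fail**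

Step 11 (key step). The tertiary radical may be reduced before it cyclises, which amounts to hydrogenation of the alkene. The enolate may also be protonated from the wrong face, or C7 may epimerise afterwards, since the required C7 configuration is the kinetic one. The fallback sets out from 15 and returns at 16. Irradiation at 350 nm in CH2Cl2 should give, by intramolecular enone–alkene [2+2] photocycloaddition in the straight sense (C6–C21 bond closing the six-membered ring, then C7–CH2), the cyclobutane photoadduct F1. SmI2 in THF/HMPA with t-BuOH at −78 °C then cleaves the exocyclic cyclobutane bond between C7 and the former alkene CH2, which is the bond aligned with the ketyl. The primary radical is reduced and protonated to the second methyl on C21, and protonation of the samarium enolate at C7 anti to C21 gives 16.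

Step 20 (epoxide cascade). The activated terminal epoxide may be opened in the exo mode, the epoxonium ion may be captured before the weakly nucleophilic, ester-conjugated allylsilane attacks, or the allylsilane may be protodesilylated. The fallback sets out from 27 and returns at 31; it replaces the terminating nucleophile by an electron-rich allylsilane. i-Bu2AlH (CH2Cl2, −78 °C) reduces the ester to the diepoxy allylic alcohol F2, and pivaloyl chloride/pyridine gives the pivalate F3. The same Me3SiOTf/2,6-di-tert-butyl-4-methylpyridine treatment should then give the bicyclic silyl ether F4, hydrolysed on work-up to the hydroxy pivalate F5. mCPBA gives the equatorial spiro-epoxide F6, and LiAlH4 removes the pivalate and opens the epoxide to the triol 31.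

Step 25 (fragment union). Addition of the sulfonyl carbanion to the aldehyde, which lies between two fully substituted carbons, may be slow, so that enolisation of the aldehyde or self-condensation of the sulfone competes. The fallback sets out from 19 and returns at 35; it uses carbonyl addition of an organolithium and deoxygenation. I2/PPh3/imidazole converts 19 into the iodide F7. Iodine–lithium exchange with t-BuLi (Et2O/pentane, −78 °C) gives the alkyllithium F8, which adds to aldehyde 33 to give the C9 carbinol F9 as an epimer mixture. NaH/CS2/MeI forms the xanthate F10, and Bu3SnH/AIBN (toluene, 90 °C, Barton–McCombie) removes the oxygen to give 35.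

Further compounds
F1 | step 11 | cyclobutane photoadduct of 15 (bonds C6–C21 and C7–CH2 formed, cis-fused) | O=C1CC[C@H]2[C@H]3[C@]1(CO[Si](CC)(CC)CC)C[C@@]3(C)CC[C@]2(C)O[Si](CC)(CC)CC
F2 | step 20 | (2Z,6S,7S,10S)-6,7:10,11-diepoxy-7,11-dimethyl-3-[(trimethylsilyl)methyl]dodec-2-en-1-ol | OC/C=C(\C[Si](C)(C)C)CC[C@@H]1O[C@@]1(C)CC[C@@H]1OC1(C)C
F3 | step 20 | (2Z,6S,7S,10S)-6,7:10,11-diepoxy-7,11-dimethyl-3-[(trimethylsilyl)methyl]dodec-2-en-1-yl pivalate | CC(C)(C)C(=O)OC/C=C(\C[Si](C)(C)C)CC[C@@H]1O[C@@]1(C)CC[C@@H]1OC1(C)C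
F4 | step 20 | [(3S,5aS,6R,9aS)-2,2,5a-trimethyl-7-methylidene-3-[(trimethylsilyl)oxy]decahydro-1-benzoxepin-6-yl]methyl pivalate | CC(C)(C)C(=O)OC[C@H]1[C@]2(C)CC[C@H](O[Si](C)(C)C)C(C)(C)O[C@H]2CCC1=C
F5 | step 20 | [(3S,5aS,6R,9aS)-3-hydroxy-2,2,5a-trimethyl-7-methylidenedecahydro-1-benzoxepin-6-yl]methyl pivalate | CC(C)(C)C(=O)OC[C@H]1[C@]2(C)CC[C@H](O)C(C)(C)O[C@H]2CCC1=C
F6 | step 20 | spiro-epoxide of F5 at the exocyclic alkene (oxygen equatorial) | CC(C)(C)C(=O)OC[C@H]1[C@]2(C)CC[C@H](O)C(C)(C)O[C@H]2CC[C@@]13CO3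
F7 | step 25 | primary iodide from 19 (C8–I) | CC1=CC[C@H]2[C@@H]([C@@H]1CI)C(C)(C)CC[C@]2(C)O[Si](CC)(CC)CC
F8 | step 25 | primary alkyllithium from F7 (C8–Li) | CC1=CC[C@H]2[C@@H]([C@@H]1C[Li])C(C)(C)CC[C@]2(C)O[Si](CC)(CC)CC
F9 | step 25 | C9 carbinol adduct of F8 and 33 (both C9 epimers) | CC1=CC[C@H]2[C@@H]([C@@H]1CC(O)[C@H]1[C@]3(C)CC[C@H](O[Si](CC)(CC)CC)C(C)(C)O[C@H]3CC[C@]1(C)O[Si](CC)(CC)CC)C(C)(C)CC[C@]2(C)O[Si](CC)(CC)CC
F10 | step 25 | S-methyl xanthate of F9 | CC1=CC[C@H]2[C@@H]([C@@H]1CC(OC(=S)SC)[C@H]1[C@]3(C)CC[C@H](O[Si](CC)(CC)CC)C(C)(C)O[C@H]3CC[C@]1(C)O[Si](CC)(CC)CC)C(C)(C)CC[C@]2(C)O[Si](CC)(CC)CC
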